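## The problem

The target is a linear procyanidin trimer in which an upper (−)-epicatechin 3-O-gallate is bonded from C4 to C6 of a second epicatechin 3-O-gallate, whose C4 is bonded to C8 of a lower (+)-catechin; it holds eight stereocentres, two gallate esters, eighteen phenols and one secondary alcohol. Upper C2/C3 and lower C2/C3 can be taken from the natural flavan-3-ols, and upper C4 can be set trans to its C3 gallate by neighbouring-group participation. What remains is the middle unit: three contiguous centres (2,3-cis, 3,4-trans) on a ring A that is substituted at C6 rather than at the inherently more reactive C8. Middle C4 is a diarylmethine flanked by four ortho oxygen substituents, so its bond to lower C8 needs a stabilised cation or an equivalent of one; once C4 is set it can direct C3, and C3 can direct C2. The free polyphenol is oxidised by air under base, epimerises at C2 through ring opening and loses its interflavan bonds under acid, and the gallates can migrate or hydrolyse, so all phenols travel as benzyl ethers and are released last by neutral hydrogenolysis. The feature that allows a short route appears when middle ring C is opened at O1–C2 and C2 is written as an aldehyde: C4, C3 and C2 are then the β-carbon, α-carbon and carbonyl carbon of a cinnamaldehyde on middle ring A. C4 asks for an aryl nucleophile (lower C8) and C3 for an electrophilic oxygen (the gallate), which is the polarity sequence of iminium followed by enamine activation. O1 must come from the ring-A oxygen ortho to this side chain and para to the upper unit, so marking that one oxygen also fixes the 4→6 connectivity.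

## Retrosynthesis

**Target 33 to 32.** The nineteen benzyl ethers of 32 are cut last. No other disconnection is reasonable on the free polyphenol, and hydrogenolysis leaves esters, diarylmethine bonds and stereocentres alone.

**32 to keto phenol 30 (through hemiketal 31).** Middle ring C is opened at O1–C2 and C2 is raised to the ketone level, so the cut is the C2–H bond together with O1–C2. The neighbouring cut, an invertive Mitsunobu closure of an anti alcohol, needs a diastereoselective aryl addition and a clean SN2 reaction at an electron-rich benzylic carbon next to a participating gallate. The ketone route is indifferent to the carbinol configuration and sets C2 by hydride delivery to a cyclic oxocarbenium ion, where torsional preference and gallate participation point the same way. The forward reaction must give 2,3-cis. Phenol 30 comes from its silyl ether 29.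

**29 to aldehyde 24 and aryl bromide 25.** The C2–C1′ bond to ring B is cut, leaving alcohol 28 and then the α-galloyloxy aldehyde 24. Ring B is a simple catechol unit and is best added late. The forward reaction must touch neither the two gallates nor C3, which points to an aryltitanium reagent.

**24 to enal 12, trifluoroborate 19 and peroxide 22.** This is the central cut: middle C4–lower C8 and middle C3–O(gallate) in one operation. Cutting only C4–C8 in a closed middle unit (flavan-4-yl cation chemistry) would need a preformed epicatechin unit joined at C6 and a blocking group at C8. Here the acyclic enal has no C8 problem and the gallate arrives with the correct oxidation level. The precursors are far simpler: 12 holds only the upper unit, 19 only the lower unit. The forward reaction must set C4 and C3 under catalyst control in the relationship that becomes 3,4-trans.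

**12 to bromide 9 and boronate 10; 9 to electrophile 5 and arene 8.** The aryl–vinyl bond is cut first, then the upper C4–middle C6 bond. A formylation of the adduct itself would not distinguish middle ring A from the equally electron-rich ring A of the upper unit. The carbon handle (bromine) is therefore placed on the small arene before the coupling. In 8 the bromine also presses the triisopropylsilyl group over the one competing arene position. The forward coupling must occur between the two benzyloxy groups and trans to the C3 gallate.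

**5 to 3 and acid 4; 3 to 2 to (−)-epicatechin 1; 8 to 7 to phenol 6.** These are protecting-group and activation steps of established kinds: benzylation, oxidative C4 alkoxylation, esterification, ortho-bromination and silylation.

**19 to bromide 16 to 15 to 14 to (+)-catechin 13.** The boron is placed at C8 through the known C8-selective bromination, followed by halogen–metal exchange and borylation.

**22 to peroxy acid 21 and acid 4; 21 to 4 through acid chloride 20.** The peroxide is cut at one acyl–oxygen bond into acid 4 and its own peroxy acid 21. Joining two defined halves, rather than acylating hydrogen peroxide twice in one flask, keeps the anhydride of 4 out of the product and lets the oxidant be titrated before use. Both halves come from the acid that also furnishes the upper gallate.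

## Roads not taken

**Alternative 1:** The cut runs through middle ring A itself (C4a–C8a, C5–C6, C7–C8). In the forward direction RhCl(PPh3)3 would cyclotrimerise the silicon-tethered triyne A1 to A2, closing ring A, ring C and a temporary silicon-bridged ring at once.
- Merits: the substitution pattern of ring A is written into the tether, so the 4→6 connectivity is certain and does not lean on any arene selectivity. In this respect it is better than step 6 of the chosen plan, which relies on a steric bias.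
- Weak points: all three alkynes of A1 carry oxygen (two silyl ynol ethers on one silicon and an alkynyl ether), and such groups hydrolyse and form ketenes easily. The key step creates no stereocentre, so upper C4 and middle C2, C3 and C4 must all be set beforehand on an open chain. C4 would be a propargylic carbon bearing the very electron-rich catechin ring and would ionise readily. After the key step the silicon bridge must be removed, two phenols protected and two silyl ethers exchanged for gallates.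
- Comparison: the chosen plan sets two of the three difficult centres in its key step and installs the gallate directly, with fewer fragile intermediates.

**Alternative 2:** The cut is middle C4–C4a with closure of ring C. Acid or hexafluoroisopropanol would activate the trans-epoxide A3 so that an ortho carbon of the aryl ether attacks the benzylic epoxide carbon 6-endo, giving A4.
- Merits: the two ortho carbons of the para-oxygenated ring are equivalent, so the 4→6 pattern is automatic and no bromine or silyl marker is needed. The opening is stereospecific in principle (inversion at C4, C3 oxygen retained, hence 3,4-trans). A4 is only a galloylation and a hydrogenolysis from the target. In ring-A logic and in closeness to the target this road is better than the chosen one.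
- Weak points: the epoxide carbon carries the 2,4,6-trioxygenated catechin ring and will ionise with any acid. SN1 capture (loss of the 3,4-trans relationship) and hydride shift to the ketone then compete with the stereospecific opening. The aryl alkyl ether O1–C2, at a benzylic carbon of fixed configuration on a hindered phenol, must be made first and must survive the acid. The attacking carbon is flanked by the upper unit's neighbourhood.
- Comparison: the chosen plan makes the crowded C4–C8 bond in the key step under catalyst control instead of requiring it beforehand inside a labile epoxide, and its C3 oxygen arrives already as the gallate.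

**Alternative 3:** The cut removes both upper rings B (upper and middle C2–C1′). The boronic acid A7 would esterify each 3-hydroxyl of the bis-lactol A5, BF3·OEt2 would ionise the lactols, and each boronate would pass its aryl group to C2, giving A6.
- Merits: aryl delivery from the 3-oxygen gives 2,3-cis by construction, for both upper units at once. The chosen plan needs an addition, an oxidation and a reduction for that relationship in the middle unit alone, so here this road is better. A6 has both 3-hydroxyls free for a double galloylation.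
- Weak points: neither upper unit can come from epicatechin, so the whole core with two lactol rings, both C4 centres and both interflavan bonds must be built from scratch. Under BF3·OEt2 the oxocarbenium ions sit beside three phloroglucinol-type rings that can attack them. Two stereochemical events on one molecule multiply any leakage.
- Comparison: the chosen plan takes the upper unit whole from the chiral pool and builds only the middle unit.

Key step: step 14

Assumptions: compounds 4, 6, 10 and 25 are taken as purchasable. The facial sense of the imidazolidinone is taken from the established behaviour of its (2S,5S) enantiomer with (E)-enals and carbon π-nucleophiles; if the sense is reversed on this substrate, the mirror-image salt is used.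

## Route

Step 1
Reactants: 1 (−)-epicatechin
Product: 2 5,7,3′,4′-tetra-O-benzyl-(−)-epicatechin
Conditions: BnBr (4.4 equiv), K2CO3, DMF, −10 °C → rt
Reagents that add atoms: benzyl bromide, BrCc1ccccc1
Why: Williamson etherification; the four phenols are far more acidic than the 3-hydroxyl, and carbonate at low temperature under inert gas does not open ring C, so C2 and C3 keep their configuration.

Step 2
Reactants: 2 5,7,3′,4′-tetra-O-benzyl-(−)-epicatechin
Product: 3 (2R,3R,4S)-5,7,3′,4′-tetra-O-benzyl-4-(2-ethoxyethoxy)flavan-3-ol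
Conditions: DDQ (2 equiv), 2-ethoxyethanol (5 equiv), CH2Cl2, rt
Reagents that add atoms: 2-ethoxyethanol, CCOCCO
Why: DDQ removes hydride from C4 to give a cation stabilised by ring A, and the alcohol adds trans to the 3-hydroxyl (benzylic oxidative alkoxylation); the C4 configuration has no later consequence because the group leaves again in step 6.

Step 3
Reactants: 3 (2R,3R,4S)-5,7,3′,4′-tetra-O-benzyl-4-(2-ethoxyethoxy)flavan-3-ol; 4 3,4,5-tris(benzyloxy)benzoic acid
Product: 5 3-O-[3,4,5-tris(benzyloxy)benzoyl] ester of 3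
Conditions: 4 (1.5 equiv), DCC, DMAP, CH2Cl2, rt
Reagents that add atoms: none
Why: Steglich esterification of the secondary alcohol; no stereocentre is touched.

Step 4
Reactants: 6 3,5-bis(benzyloxy)phenol
Product: 7 3,5-bis(benzyloxy)-2-bromophenol
Conditions: NBS (1.0 equiv), i-Pr2NH (10 mol %), CH2Cl2, −78 → 0 °C
Reagents that add atoms: N-bromosuccinimide, BrN1C(=O)CCC1=O
Why: Amine-mediated bromination of a phenol, in which the hydrogen-bonded N-bromoamine delivers bromine ortho to the hydroxyl; one equivalent at low temperature should stop at the monobromide because the first bromine deactivates the ring.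

Step 5
Reactants: 7 3,5-bis(benzyloxy)-2-bromophenol
Product: 8 [3,5-bis(benzyloxy)-2-bromophenoxy]tri(propan-2-yl)silane
Conditions: TIPSCl, imidazole, DMF, rt
Reagents that add atoms: chlorotri(propan-2-yl)silane, CC(C)[Si](Cl)(C(C)C)C(C)C
Why: Silylation of the only free hydroxyl; this oxygen is the one that later becomes O1 of the middle unit.

Step 6
Reactants: 5 3-O-[3,4,5-tris(benzyloxy)benzoyl] ester of 3; 8 [3,5-bis(benzyloxy)-2-bromophenoxy]tri(propan-2-yl)silane
Product: 9 hepta-O-benzyl-(−)-epicatechin gallate bearing at C4 (4β, 3,4-trans, 2R,3R,4R) a 2,6-bis(benzyloxy)-3-bromo-4-(triisopropylsilyloxy)phenyl group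
Conditions: 8 (3 equiv), TMSOTf (0.2 equiv), CH2Cl2, −78 → −40 °C
Reagents that add atoms: none
Why: The Lewis acid ionises the C4 ether to a flavan-4-yl cation that the C3 gallate bridges on its own face, so the arene attacks trans to it (Friedel–Crafts alkylation with neighbouring-group participation). Of the two free arene positions, the one between the benzyloxy groups and para to the silyloxy group should react, because the bromine forces the triisopropylsilyl group over the other.

Step 7
Reactants: 9 aryl bromide from step 6; 10 (E)-2-(3,3-diethoxyprop-1-en-1-yl)-4,4,5,5-tetramethyl-1,3,2-dioxaborolane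
Product: 12 (E)-3-[2,4-bis(benzyloxy)-3-(hepta-O-benzyl-epicatechin-gallate-4β-yl)-6-(triisopropylsilyloxy)phenyl]prop-2-enal, via diethyl acetal 11 (not isolated)
Conditions: Pd(OAc)2 (5 mol %), SPhos (10 mol %), K3PO4, toluene/H2O (10:1), 80 °C; then 1 M HCl, THF, 0 °C
Reagents that add atoms: water, O
Why: Suzuki–Miyaura coupling of a di-ortho-substituted electron-rich aryl bromide, for which the biarylphosphine is suited, with retention of the E geometry of the boronate; the allylic acetal then hydrolyses under acid too mild for the silyl ether or the gallate.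

Step 8
Reactants: 13 (+)-catechin
Product: 14 5,7,3′,4′-tetra-O-benzyl-(+)-catechin
Conditions: BnBr (4.4 equiv), K2CO3, DMF, 0 °C → rt
Reagents that add atoms: benzyl bromide, BrCc1ccccc1
Why: Williamson etherification of the four phenols, as in step 1.

Step 9
Reactants: 14 5,7,3′,4′-tetra-O-benzyl-(+)-catechin
Product: 15 3,5,7,3′,4′-penta-O-benzyl-(+)-catechin
Conditions: NaH, BnBr, DMF, 0 °C → rt
Reagents that add atoms: benzyl bromide, BrCc1ccccc1
Why: Williamson etherification of the secondary alcohol, which must be masked for the lithiation of step 11 and is released with the other benzyl groups at the end.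

Step 10
Reactants: 15 3,5,7,3′,4′-penta-O-benzyl-(+)-catechin
Product: 16 8-bromo-3,5,7,3′,4′-penta-O-benzyl-(+)-catechin
Conditions: NBS (1.05 equiv), CH2Cl2, −78 °C → rt
Reagents that add atoms: N-bromosuccinimide, BrN1C(=O)CCC1=O
Why: Electrophilic bromination of ring A, which in benzylated flavan-3-ols goes to C8, the position next to the ring oxygen.

Step 11
Reactants: 16 8-bromo-3,5,7,3′,4′-penta-O-benzyl-(+)-catechin
Product: 19 potassium (3,5,7,3′,4′-penta-O-benzyl-(+)-catechin-8-yl)trifluoroborate, via aryllithium 17 (not isolated), via lithium triisopropoxyborate 18 (not isolated)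
Conditions: n-BuLi, THF, −78 °C; B(OiPr)3, −78 °C → rt; aq KHF2, rt
Reagents that add atoms: triisopropyl borate, CC(C)OB(OC(C)C)OC(C)C; potassium hydrogen difluoride, [K+].F.[F-]
Why: Bromine–lithium exchange, borylation and fluoride exchange in one flask; the trifluoroborate is the storable form of a 2,6-dioxygenated arylboron species whose boronic acid would protodeboronate.

Step 12
Reactants: 4 3,4,5-tris(benzyloxy)benzoic acid
Product: 21 3,4,5-tris(benzyloxy)perbenzoic acid, via acid chloride 20 (not isolated)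
Conditions: (COCl)2, DMF (cat.), CH2Cl2, 0 °C → rt, evaporate; then H2O2 (30 % aq, 3 equiv), NaOH, MgSO4·7H2O, dioxane/H2O, 0–10 °C; cold dil. H2SO4
Reagents that add atoms: hydrogen peroxide, OO
Why: Vilsmeier-type chlorination gives the aroyl chloride, and its perhydrolysis with alkaline hydrogen peroxide stabilised by MgSO4 is the standard preparation of substituted perbenzoic acids; benzyl ethers are inert to both stages, excess hydroperoxide cleaves any diaroyl peroxide formed back to the peracid salt, and the peracid is titrated iodometrically and used at once.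

Step 13
Reactants: 21 3,4,5-tris(benzyloxy)perbenzoic acid; 4 3,4,5-tris(benzyloxy)benzoic acid
Product: 22 bis[3,4,5-tris(benzyloxy)benzoyl] peroxide
Conditions: 21 (1.0 equiv), 4 (1.0 equiv), DCC (1.05 equiv), CH2Cl2/Et2O, 0 °C
Reagents that add atoms: none
Why: Carbodiimide coupling of a carboxylic acid with a peroxy acid, the established route to diacyl peroxides: the peracid, the stronger nucleophile through the alpha effect, intercepts the O-acylisourea of 4, so that little anhydride forms; the peroxide is kept cold and used soon because electron-rich diaroyl peroxides decompose on storage.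

Step 14
Reactants: 12 enal from step 7; 19 potassium (penta-O-benzylcatechin-8-yl)trifluoroborate; 22 bis[3,4,5-tris(benzyloxy)benzoyl] peroxide
Product: 24 (2R,3S)-3-(penta-O-benzylcatechin-8-yl)-3-[aryl of 12]-2-[3,4,5-tris(benzyloxy)benzoyloxy]propanal, via diaryl aldehyde 23 (not isolated)
Conditions: (2R,5R)-5-benzyl-2-tert-butyl-3-methylimidazolidin-4-one·CF3CO2H (30 mol %), 19 (2.0 equiv), HF (48 % aq, 1.0 equiv), DME, −20 → 4 °C; then 22 (1.5 equiv), hydroquinone (10 mol %), THF, 0 °C → rt
Reagents that add atoms: none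
Why: Proposed new method: the amine salt condenses with enal 12 to an (E)-iminium ion whose β-carbon (middle C4) is attacked by the ipso carbon of trifluoroborate 19, boron leaving as BF3 that HF turns into KBF4, and hydrolysis gives aldehyde 23; the same amine then forms the (E)-enamine of 23, whose α-carbon (middle C3) attacks the O–O bond of peroxide 22, added only at this stage, and hydrolysis gives 24. The closest known reactions are the amine-catalysed conjugate addition of aryl and heteroaryl trifluoroborates to enals, iminium–enamine cascades that end in an α-heteroatom bond, and the amine-catalysed α-benzoyloxylation of aldehydes with dibenzoyl peroxide; new are the strongly donor-substituted, di-ortho-substituted β-aryl enal, the di-ortho-substituted aryl nucleophile and an oxygen electrophile as second partner. No ring closes. C4 is set by the catalyst: its benzyl group covers one face of the iminium ion, and by analogy with the known sense of the (2S,5S) enantiomer the (2R,5R) enantiomer leaves open the face that gives the (S) centre of 23 and 24. C3 is set by the same shielding in the enamine, so that aryl and acyloxy groups end up on the same face of the former E double bond (syn in the extended chain), which is the relationship that becomes 3,4-trans once O1–C2 is closed. The step needs β-attack and not carbonyl attack (secured by iminium activation), attack of the catechin ring at C8 and not C6 (secured by the position of boron), and acyloxylation at carbon and not at nitrogen (helped by the hindered imidazolidinone nitrogen and by hydroquinone, which suppresses radical chains). Adding the peroxide after the arylation keeps it from oxidising the trifluoroborate, and the only oxygen able to become O1 later is the silylated one, ortho to the side chain and para to the upper unit, which fixes the 4→6 pattern.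

Step 15
Reactants: 24 α-galloyloxy aldehyde from step 14; 25 4-bromo-1,2-bis(benzyloxy)benzene
Product: 28 (2R,3S)-1-[3,4-bis(benzyloxy)phenyl]-1-hydroxy-3,3-diarylpropan-2-yl 3,4,5-tris(benzyloxy)benzoate (both C1 epimers), via aryllithium 26 (not isolated), via aryltitanium triisopropoxide 27 (not isolated)
Conditions: 25, n-BuLi, THF, −78 °C; ClTi(OiPr)3, −78 °C; then 24, −78 → −20 °C; aq NH4Cl
Reagents that add atoms: none
Why: Aryltitanium triisopropoxides add to aldehydes but not to esters, and the titanium alkoxide formed is too weakly basic to enolise the aldehyde or to draw the neighbouring gallate over (chemoselective 1,2-addition). The new carbinol centre is expected mainly anti (Felkin–Anh model with the acyloxy group as polar substituent) but need not be controlled, since it is oxidised in step 16.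

Step 16
Reactants: 28 carbinol from step 15
Product: 29 (2R,3S)-1-[3,4-bis(benzyloxy)phenyl]-1-oxo-3,3-diarylpropan-2-yl 3,4,5-tris(benzyloxy)benzoate
Conditions: Dess–Martin periodinane, CH2Cl2, 0 °C → rt
Reagents that add atoms: none
Why: Dess–Martin oxidation of a benzylic secondary alcohol without base; both epimers converge on one ketone, and C3, now α to the ketone, is shielded by two bulky neighbours.

Step 17
Reactants: 29 aryl ketone from step 16
Product: 30 keto phenol obtained from 29 by loss of the triisopropylsilyl group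
Conditions: TBAF (1.1 equiv), AcOH (1.2 equiv), THF, 0 °C
Reagents that add atoms: none
Why: Fluoride cleaves the aryl silyl ether, and acetic acid buffers the phenoxide so that the α-acyloxy ketone does not epimerise and the gallate does not migrate; 30 is expected to stand in equilibrium with its cyclic hemiketal 31.

Step 18
Reactants: 30 keto phenol from step 17
Product: 32 nonadeca-O-benzyl derivative of the target, via cyclic hemiketal 31 (not isolated)
Conditions: Et3SiH (5 equiv), TMSOTf (0.3 equiv), CH2Cl2, −78 → −40 °C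
Reagents that add atoms: none
Why: The phenol adds to the activated ketone (6-exo-trig), hemiketal 31 ionises to a 2-aryl oxocarbenium ion, and the silane reduces it (reductive etherification, the reaction type that turns aryl hemiketals into C-aryl glycosides). Hydride is expected on the face opposite the pseudoaxial C3 gallate, for torsional reasons and because the gallate carbonyl can bridge that face; this places the C2 aryl group equatorial and cis to the gallate (2,3-cis, 2R).

Step 19
Reactants: 32 nonadeca-O-benzyl derivative of the target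
Product: 33 target
Conditions: H2 (1 atm), Pd(OH)2/C, THF/MeOH/H2O, rt
Reagents that add atoms: none
Why: Hydrogenolysis of nineteen benzyl ethers under neutral conditions; esters, diarylmethine bonds and stereocentres are not affected.

## Compound list

1 | (−)-epicatechin, (2R,3R) | O[C@@H]1Cc2c(O)cc(O)cc2O[C@@H]1c1ccc(O)c(O)c1 | starting material
2 | 5,7,3′,4′-tetra-O-benzyl-(−)-epicatechin | O[C@@H]1Cc2c(OCc9ccccc9)cc(OCc9ccccc9)cc2O[C@@H]1c1ccc(OCc9ccccc9)c(OCc9ccccc9)c1 | intermediate
3 | (2R,3R,4S)-5,7,3′,4′-tetra-O-benzyl-4-(2-ethoxyethoxy)flavan-3-ol (4β ether, 3,4-trans) | O[C@@H]1[C@@H](OCCOCC)c2c(OCc9ccccc9)cc(OCc9ccccc9)cc2O[C@@H]1c1ccc(OCc9ccccc9)c(OCc9ccccc9)c1 | intermediate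
4 | 3,4,5-tris(benzyloxy)benzoic acid | OC(=O)c1cc(OCc9ccccc9)c(OCc9ccccc9)c(OCc9ccccc9)c1 | starting material
5 | 3-O-[3,4,5-tris(benzyloxy)benzoyl] ester of 3 | O=C(O[C@@H]1[C@@H](OCCOCC)c2c(OCc9ccccc9)cc(OCc9ccccc9)cc2O[C@@H]1c1ccc(OCc9ccccc9)c(OCc9ccccc9)c1)c1cc(OCc9ccccc9)c(OCc9ccccc9)c(OCc9ccccc9)c1 | intermediate
6 | 3,5-bis(benzyloxy)phenol | Oc1cc(OCc9ccccc9)cc(OCc9ccccc9)c1 | starting material
7 | 3,5-bis(benzyloxy)-2-bromophenol | Oc1c(Br)c(OCc9ccccc9)cc(OCc9ccccc9)c1 | intermediate
8 | [3,5-bis(benzyloxy)-2-bromophenoxy]tri(propan-2-yl)silane | CC(C)[Si](C(C)C)(C(C)C)Oc1c(Br)c(OCc9ccccc9)cc(OCc9ccccc9)c1 | intermediate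
9 | hepta-O-benzyl-(−)-epicatechin gallate with a 2,6-bis(benzyloxy)-3-bromo-4-(triisopropylsilyloxy)phenyl group at C4β (2R,3R,4R) | O=C(O[C@@H]1[C@@H](c2c(OCc9ccccc9)cc(O[Si](C(C)C)(C(C)C)C(C)C)c(Br)c2OCc9ccccc9)c2c(OCc9ccccc9)cc(OCc9ccccc9)cc2O[C@@H]1c1ccc(OCc9ccccc9)c(OCc9ccccc9)c1)c1cc(OCc9ccccc9)c(OCc9ccccc9)c(OCc9ccccc9)c1 | intermediate
10 | (E)-2-(3,3-diethoxyprop-1-en-1-yl)-4,4,5,5-tetramethyl-1,3,2-dioxaborolane | CCOC(OCC)/C=C/B1OC(C)(C)C(C)(C)O1 | starting material
11 | diethyl acetal of enal 12 | O=C(O[C@@H]1[C@@H](c2c(OCc9ccccc9)cc(O[Si](C(C)C)(C(C)C)C(C)C)c(/C=C/C(OCC)OCC)c2OCc9ccccc9)c2c(OCc9ccccc9)cc(OCc9ccccc9)cc2O[C@@H]1c1ccc(OCc9ccccc9)c(OCc9ccccc9)c1)c1cc(OCc9ccccc9)c(OCc9ccccc9)c(OCc9ccccc9)c1 | intermediate (not isolated)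
12 | (E)-3-[2,4-bis(benzyloxy)-3-(hepta-O-benzyl-epicatechin-gallate-4β-yl)-6-(triisopropylsilyloxy)phenyl]prop-2-enal | O=C(O[C@@H]1[C@@H](c2c(OCc9ccccc9)cc(O[Si](C(C)C)(C(C)C)C(C)C)c(/C=C/C=O)c2OCc9ccccc9)c2c(OCc9ccccc9)cc(OCc9ccccc9)cc2O[C@@H]1c1ccc(OCc9ccccc9)c(OCc9ccccc9)c1)c1cc(OCc9ccccc9)c(OCc9ccccc9)c(OCc9ccccc9)c1 | intermediate
13 | (+)-catechin, (2R,3S) | O[C@H]1Cc2c(O)cc(O)cc2O[C@@H]1c1ccc(O)c(O)c1 | starting material
14 | 5,7,3′,4′-tetra-O-benzyl-(+)-catechin | O[C@H]1Cc2c(OCc9ccccc9)cc(OCc9ccccc9)cc2O[C@@H]1c1ccc(OCc9ccccc9)c(OCc9ccccc9)c1 | intermediate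
15 | 3,5,7,3′,4′-penta-O-benzyl-(+)-catechin | c1c(OCc9ccccc9)cc(OCc9ccccc9)c2c1O[C@H](c1ccc(OCc9ccccc9)c(OCc9ccccc9)c1)[C@@H](OCc9ccccc9)C2 | intermediate
16 | 8-bromo-3,5,7,3′,4′-penta-O-benzyl-(+)-catechin | Brc1c(OCc9ccccc9)cc(OCc9ccccc9)c2c1O[C@H](c1ccc(OCc9ccccc9)c(OCc9ccccc9)c1)[C@@H](OCc9ccccc9)C2 | intermediate
17 | 8-lithio-3,5,7,3′,4′-penta-O-benzyl-(+)-catechin | [Li]c1c(OCc9ccccc9)cc(OCc9ccccc9)c2c1O[C@H](c1ccc(OCc9ccccc9)c(OCc9ccccc9)c1)[C@@H](OCc9ccccc9)C2 | intermediate (not isolated)
18 | lithium (penta-O-benzylcatechin-8-yl)triisopropoxyborate | [Li+].CC(C)O[B-](OC(C)C)(OC(C)C)c1c(OCc9ccccc9)cc(OCc9ccccc9)c2c1O[C@H](c1ccc(OCc9ccccc9)c(OCc9ccccc9)c1)[C@@H](OCc9ccccc9)C2 | intermediate (not isolated)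
19 | potassium (3,5,7,3′,4′-penta-O-benzyl-(+)-catechin-8-yl)trifluoroborate | [K+].F[B-](F)(F)c1c(OCc9ccccc9)cc(OCc9ccccc9)c2c1O[C@H](c1ccc(OCc9ccccc9)c(OCc9ccccc9)c1)[C@@H](OCc9ccccc9)C2 | intermediate
20 | 3,4,5-tris(benzyloxy)benzoyl chloride | ClC(=O)c1cc(OCc9ccccc9)c(OCc9ccccc9)c(OCc9ccccc9)c1 | intermediate (not isolated)
21 | 3,4,5-tris(benzyloxy)perbenzoic acid (3,4,5-tris(benzyloxy)benzenecarboperoxoic acid) | OOC(=O)c1cc(OCc9ccccc9)c(OCc9ccccc9)c(OCc9ccccc9)c1 | intermediate
22 | bis[3,4,5-tris(benzyloxy)benzoyl] peroxide | O=C(OOC(=O)c1cc(OCc9ccccc9)c(OCc9ccccc9)c(OCc9ccccc9)c1)c1cc(OCc9ccccc9)c(OCc9ccccc9)c(OCc9ccccc9)c1 | intermediate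
23 | (3S)-3-(penta-O-benzylcatechin-8-yl)-3-[aryl of 12]propanal | O=C(O[C@@H]1[C@@H](c2c(OCc9ccccc9)cc(O[Si](C(C)C)(C(C)C)C(C)C)c(c2OCc9ccccc9)[C@H](c4c(OCc9ccccc9)cc(OCc9ccccc9)c5c4O[C@H](c6ccc(OCc9ccccc9)c(OCc9ccccc9)c6)[C@@H](OCc9ccccc9)C5)CC=O)c2c(OCc9ccccc9)cc(OCc9ccccc9)cc2O[C@@H]1c1ccc(OCc9ccccc9)c(OCc9ccccc9)c1)c1cc(OCc9ccccc9)c(OCc9ccccc9)c(OCc9ccccc9)c1 | intermediate (not isolated)
24 | (2R,3S)-3-(penta-O-benzylcatechin-8-yl)-3-[aryl of 12]-2-[3,4,5-tris(benzyloxy)benzoyloxy]propanal (aryl and acyloxy syn in the extended chain) | O=C(O[C@@H]1[C@@H](c2c(OCc9ccccc9)cc(O[Si](C(C)C)(C(C)C)C(C)C)c(c2OCc9ccccc9)[C@H](c4c(OCc9ccccc9)cc(OCc9ccccc9)c5c4O[C@H](c6ccc(OCc9ccccc9)c(OCc9ccccc9)c6)[C@@H](OCc9ccccc9)C5)[C@@H](OC(=O)c7cc(OCc9ccccc9)c(OCc9ccccc9)c(OCc9ccccc9)c7)C=O)c2c(OCc9ccccc9)cc(OCc9ccccc9)cc2O[C@@H]1c1ccc(OCc9ccccc9)c(OCc9ccccc9)c1)c1cc(OCc9ccccc9)c(OCc9ccccc9)c(OCc9ccccc9)c1 | intermediate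
25 | 4-bromo-1,2-bis(benzyloxy)benzene | Brc1ccc(OCc9ccccc9)c(OCc9ccccc9)c1 | starting material
26 | [3,4-bis(benzyloxy)phenyl]lithium | [Li]c1ccc(OCc9ccccc9)c(OCc9ccccc9)c1 | intermediate (not isolated)
27 | [3,4-bis(benzyloxy)phenyl]titanium triisopropoxide | CC(C)O[Ti](OC(C)C)(OC(C)C)c1ccc(OCc9ccccc9)c(OCc9ccccc9)c1 | intermediate (not isolated)
28 | (2R,3S)-1-[3,4-bis(benzyloxy)phenyl]-1-hydroxy-3,3-diarylpropan-2-yl 3,4,5-tris(benzyloxy)benzoate, mixture of C1 epimers | O=C(O[C@@H]1[C@@H](c2c(OCc9ccccc9)cc(O[Si](C(C)C)(C(C)C)C(C)C)c(c2OCc9ccccc9)[C@H](c4c(OCc9ccccc9)cc(OCc9ccccc9)c5c4O[C@H](c6ccc(OCc9ccccc9)c(OCc9ccccc9)c6)[C@@H](OCc9ccccc9)C5)[C@@H](OC(=O)c7cc(OCc9ccccc9)c(OCc9ccccc9)c(OCc9ccccc9)c7)C(O)c8ccc(OCc9ccccc9)c(OCc9ccccc9)c8)c2c(OCc9ccccc9)cc(OCc9ccccc9)cc2O[C@@H]1c1ccc(OCc9ccccc9)c(OCc9ccccc9)c1)c1cc(OCc9ccccc9)c(OCc9ccccc9)c(OCc9ccccc9)c1 | intermediate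
29 | (2R,3S)-1-[3,4-bis(benzyloxy)phenyl]-1-oxo-3,3-diarylpropan-2-yl 3,4,5-tris(benzyloxy)benzoate | O=C(O[C@@H]1[C@@H](c2c(OCc9ccccc9)cc(O[Si](C(C)C)(C(C)C)C(C)C)c(c2OCc9ccccc9)[C@H](c4c(OCc9ccccc9)cc(OCc9ccccc9)c5c4O[C@H](c6ccc(OCc9ccccc9)c(OCc9ccccc9)c6)[C@@H](OCc9ccccc9)C5)[C@@H](OC(=O)c7cc(OCc9ccccc9)c(OCc9ccccc9)c(OCc9ccccc9)c7)C(=O)c8ccc(OCc9ccccc9)c(OCc9ccccc9)c8)c2c(OCc9ccccc9)cc(OCc9ccccc9)cc2O[C@@H]1c1ccc(OCc9ccccc9)c(OCc9ccccc9)c1)c1cc(OCc9ccccc9)c(OCc9ccccc9)c(OCc9ccccc9)c1 | intermediate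
30 | keto phenol: 29 with the silyl ether replaced by a free hydroxyl (same configuration; the C3 descriptor becomes R only through changed priorities) | O=C(O[C@@H]1[C@@H](c2c(OCc9ccccc9)cc(O)c(c2OCc9ccccc9)[C@H](c4c(OCc9ccccc9)cc(OCc9ccccc9)c5c4O[C@H](c6ccc(OCc9ccccc9)c(OCc9ccccc9)c6)[C@@H](OCc9ccccc9)C5)[C@@H](OC(=O)c7cc(OCc9ccccc9)c(OCc9ccccc9)c(OCc9ccccc9)c7)C(=O)c8ccc(OCc9ccccc9)c(OCc9ccccc9)c8)c2c(OCc9ccccc9)cc(OCc9ccccc9)cc2O[C@@H]1c1ccc(OCc9ccccc9)c(OCc9ccccc9)c1)c1cc(OCc9ccccc9)c(OCc9ccccc9)c(OCc9ccccc9)c1 | intermediate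
31 | cyclic hemiketal of 30 (2-hydroxy form of the middle flavan unit, both anomers) | O=C(O[C@@H]1[C@@H](c2c(OCc9ccccc9)cc3c(c2OCc9ccccc9)[C@H](c4c(OCc9ccccc9)cc(OCc9ccccc9)c5c4O[C@H](c6ccc(OCc9ccccc9)c(OCc9ccccc9)c6)[C@@H](OCc9ccccc9)C5)[C@@H](OC(=O)c7cc(OCc9ccccc9)c(OCc9ccccc9)c(OCc9ccccc9)c7)C(O)(c8ccc(OCc9ccccc9)c(OCc9ccccc9)c8)O3)c2c(OCc9ccccc9)cc(OCc9ccccc9)cc2O[C@@H]1c1ccc(OCc9ccccc9)c(OCc9ccccc9)c1)c1cc(OCc9ccccc9)c(OCc9ccccc9)c(OCc9ccccc9)c1 | intermediate (not isolated)
32 | nonadeca-O-benzyl derivative of the target: upper and middle units 2,3-cis-3,4-trans (epicatechin type, 4β links), lower unit 2,3-trans (catechin type) | O=C(O[C@@H]1[C@@H](c2c(OCc9ccccc9)cc3c(c2OCc9ccccc9)[C@H](c4c(OCc9ccccc9)cc(OCc9ccccc9)c5c4O[C@H](c6ccc(OCc9ccccc9)c(OCc9ccccc9)c6)[C@@H](OCc9ccccc9)C5)[C@@H](OC(=O)c7cc(OCc9ccccc9)c(OCc9ccccc9)c(OCc9ccccc9)c7)[C@@H](c8ccc(OCc9ccccc9)c(OCc9ccccc9)c8)O3)c2c(OCc9ccccc9)cc(OCc9ccccc9)cc2O[C@@H]1c1ccc(OCc9ccccc9)c(OCc9ccccc9)c1)c1cc(OCc9ccccc9)c(OCc9ccccc9)c(OCc9ccccc9)c1 | intermediate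
33 | target | O=C(O[C@@H]1[C@@H](c2c(O)cc3c(c2O)[C@H](c2c(O)cc(O)c4c2O[C@H](c2ccc(O)c(O)c2)[C@@H](O)C4)[C@@H](OC(=O)c2cc(O)c(O)c(O)c2)[C@@H](c2ccc(O)c(O)c2)O3)c2c(O)cc(O)cc2O[C@@H]1c1ccc(O)c(O)c1)c1cc(O)c(O)c(O)c1 | target

## Step count and least certain steps

Total: 19 steps. Longest linear sequence: 11 steps (1, 2, 3, 6, 7, 14, 15, 16, 17, 18, 19).

**Step 14 (key step).** What may go wrong: the iminium ion of a 2,4,6-trioxygenated cinnamaldehyde is strongly stabilised and both partners are di-ortho-substituted, so the conjugate addition may be slow. Protodeboronation of 19 under the acidic fluoride conditions, or loss of the silyl group to HF, could then overtake C–C bond formation. In the second stage the peroxide may oxidise the amine nitrogen, or the catalyst may fail to override the bulky C4 neighbour when C3 is set. A second, more nucleophilic amine can be added for the enamine stage if the imidazolidinone is too slow there.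
Fallback (known chemistry, leaves the open-chain disconnection): the trimer is assembled by Lewis-acid couplings of flavan-4-yl ethers; the sequence sets out from 2, 5 and 15 and rejoins the route at 33. NBS brominates 2 at C8 to 8-bromo-tetra-O-benzylepicatechin F1, and esterification with 4 gives its gallate F2. TMSOTf-mediated coupling of 5 with F2, whose C8 is blocked, gives the (4β→6) dimer F3. DDQ with 2-ethoxyethanol activates the only remaining C4 methylene and gives the dimeric 4-(2-ethoxyethoxy) ether F4. TMSOTf-mediated coupling of F4 with an excess of 15 (C8 attack, trans to the gallate by participation) gives the bromo trimer F5, and hydrogenolysis over Pd(OH)2/C with Et3N removes bromine and benzyl groups together to give 33.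

**Step 6.** What may go wrong: the bromine-bearing, hindered arene may be too weak a nucleophile, so that the cation from 5 is captured by ring A of a second molecule of 5, or attack may occur at the position ortho to the silyloxy group.
Fallback (sets out from 5 and 6, rejoins at 12, and also removes the cross-coupling of step 7): 6 is silylated to the bromine-free, more nucleophilic ether F6, which is coupled with 5 under TMSOTf to give adduct F7, and fluoride frees the single phenol F8. Magnesium-mediated ortho-formylation (MgCl2, Et3N, paraformaldehyde) reacts only at a free phenol and therefore only on the middle ring, whose two ortho positions are equivalent; it gives salicylaldehyde F9. Resilylation gives silyl ether F10, and a Wittig reaction with (triphenylphosphoranylidene)acetaldehyde gives 12.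

**Step 15.** What may go wrong: the aryl-metal may attack a gallate carbonyl, the gallate may shift onto the new alkoxide, or C3 may epimerise through enolisation of the aldehyde.
Fallback (sets out from 24, rejoins at 29, no carbanion and no alkoxide involved): Pinnick oxidation (NaClO2, NaH2PO4, 2-methyl-2-butene) gives acid F11, and DCC with ethanethiol gives S-ethyl thioester F12. A Liebeskind–Srogl coupling with 3,4-bis(benzyloxy)phenylboronic acid (the compound listed as A7), using Pd2(dba)3, tri(2-furyl)phosphine and copper thiophene-2-carboxylate CuO2CC4H3S, then gives ketone 29 directly.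

**Step 18.** What may go wrong: hydride may be delivered to the face that gives 2,3-trans, the oxocarbenium ion may lose the C3 proton to an enol ester, or the Lewis acid may ionise an interflavan bond.
Fallback (sets out from 28, rejoins at 32; C2 is set by substitution instead of reduction): the anti (1S) epimer F13, the expected Felkin–Anh product of step 15, is separated and desilylated with buffered fluoride to phenol alcohol F14. A Mitsunobu reaction (PPh3, DIAD) closes O1–C2 with inversion to give 32. Its own hazard is participation of the gallate or ionisation at the electron-rich benzylic carbon, which is why it is not the first choice.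

## Further compounds

F1 | step 14 | 8-bromo-5,7,3′,4′-tetra-O-benzyl-(−)-epicatechin | O[C@@H]1Cc2c(OCc9ccccc9)cc(OCc9ccccc9)c(Br)c2O[C@@H]1c1ccc(OCc9ccccc9)c(OCc9ccccc9)c1
F2 | step 14 | 8-bromo-5,7,3′,4′-tetra-O-benzyl-(−)-epicatechin 3-O-[3,4,5-tris(benzyloxy)benzoate] | O=C(O[C@@H]1Cc2c(OCc9ccccc9)cc(OCc9ccccc9)c(Br)c2O[C@@H]1c1ccc(OCc9ccccc9)c(OCc9ccccc9)c1)c1cc(OCc9ccccc9)c(OCc9ccccc9)c(OCc9ccccc9)c1
F3 | step 14 | perbenzylated epicatechin gallate-(4β→6)-8-bromoepicatechin gallate | O=C(O[C@@H]1[C@@H](c2c(OCc9ccccc9)c(Br)c3c(c2OCc9ccccc9)C[C@@H](OC(=O)c7cc(OCc9ccccc9)c(OCc9ccccc9)c(OCc9ccccc9)c7)[C@@H](c8ccc(OCc9ccccc9)c(OCc9ccccc9)c8)O3)c2c(OCc9ccccc9)cc(OCc9ccccc9)cc2O[C@@H]1c1ccc(OCc9ccccc9)c(OCc9ccccc9)c1)c1cc(OCc9ccccc9)c(OCc9ccccc9)c(OCc9ccccc9)c1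
F4 | step 14 | F3 with a 4β-(2-ethoxyethoxy) group on the lower unit | O=C(O[C@@H]1[C@@H](c2c(OCc9ccccc9)c(Br)c3c(c2OCc9ccccc9)[C@H](OCCOCC)[C@@H](OC(=O)c7cc(OCc9ccccc9)c(OCc9ccccc9)c(OCc9ccccc9)c7)[C@@H](c8ccc(OCc9ccccc9)c(OCc9ccccc9)c8)O3)c2c(OCc9ccccc9)cc(OCc9ccccc9)cc2O[C@@H]1c1ccc(OCc9ccccc9)c(OCc9ccccc9)c1)c1cc(OCc9ccccc9)c(OCc9ccccc9)c(OCc9ccccc9)c1
F5 | step 14 | 32 with bromine at C8 of the middle unit | O=C(O[C@@H]1[C@@H](c2c(OCc9ccccc9)c(Br)c3c(c2OCc9ccccc9)[C@H](c4c(OCc9ccccc9)cc(OCc9ccccc9)c5c4O[C@H](c6ccc(OCc9ccccc9)c(OCc9ccccc9)c6)[C@@H](OCc9ccccc9)C5)[C@@H](OC(=O)c7cc(OCc9ccccc9)c(OCc9ccccc9)c(OCc9ccccc9)c7)[C@@H](c8ccc(OCc9ccccc9)c(OCc9ccccc9)c8)O3)c2c(OCc9ccccc9)cc(OCc9ccccc9)cc2O[C@@H]1c1ccc(OCc9ccccc9)c(OCc9ccccc9)c1)c1cc(OCc9ccccc9)c(OCc9ccccc9)c(OCc9ccccc9)c1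
F6 | step 6 | [3,5-bis(benzyloxy)phenoxy]tri(propan-2-yl)silane | CC(C)[Si](C(C)C)(C(C)C)Oc1cc(OCc9ccccc9)cc(OCc9ccccc9)c1
F7 | step 6 | hepta-O-benzyl-(−)-epicatechin gallate with a 2,6-bis(benzyloxy)-4-(triisopropylsilyloxy)phenyl group at C4β | O=C(O[C@@H]1[C@@H](c2c(OCc9ccccc9)cc(O[Si](C(C)C)(C(C)C)C(C)C)cc2OCc9ccccc9)c2c(OCc9ccccc9)cc(OCc9ccccc9)cc2O[C@@H]1c1ccc(OCc9ccccc9)c(OCc9ccccc9)c1)c1cc(OCc9ccccc9)c(OCc9ccccc9)c(OCc9ccccc9)c1
F8 | step 6 | phenol from F7 (4-hydroxy-2,6-bis(benzyloxy)phenyl group at C4β) | O=C(O[C@@H]1[C@@H](c2c(OCc9ccccc9)cc(O)cc2OCc9ccccc9)c2c(OCc9ccccc9)cc(OCc9ccccc9)cc2O[C@@H]1c1ccc(OCc9ccccc9)c(OCc9ccccc9)c1)c1cc(OCc9ccccc9)c(OCc9ccccc9)c(OCc9ccccc9)c1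
F9 | step 6 | salicylaldehyde from F8 (formyl group ortho to the free hydroxyl) | O=C(O[C@@H]1[C@@H](c2c(OCc9ccccc9)cc(O)c(C=O)c2OCc9ccccc9)c2c(OCc9ccccc9)cc(OCc9ccccc9)cc2O[C@@H]1c1ccc(OCc9ccccc9)c(OCc9ccccc9)c1)c1cc(OCc9ccccc9)c(OCc9ccccc9)c(OCc9ccccc9)c1
F10 | step 6 | triisopropylsilyl ether of F9 | O=C(O[C@@H]1[C@@H](c2c(OCc9ccccc9)cc(O[Si](C(C)C)(C(C)C)C(C)C)c(C=O)c2OCc9ccccc9)c2c(OCc9ccccc9)cc(OCc9ccccc9)cc2O[C@@H]1c1ccc(OCc9ccccc9)c(OCc9ccccc9)c1)c1cc(OCc9ccccc9)c(OCc9ccccc9)c(OCc9ccccc9)c1
F11 | step 15 | (2R,3S) carboxylic acid from aldehyde 24 | O=C(O[C@@H]1[C@@H](c2c(OCc9ccccc9)cc(O[Si](C(C)C)(C(C)C)C(C)C)c(c2OCc9ccccc9)[C@H](c4c(OCc9ccccc9)cc(OCc9ccccc9)c5c4O[C@H](c6ccc(OCc9ccccc9)c(OCc9ccccc9)c6)[C@@H](OCc9ccccc9)C5)[C@@H](OC(=O)c7cc(OCc9ccccc9)c(OCc9ccccc9)c(OCc9ccccc9)c7)C(=O)O)c2c(OCc9ccccc9)cc(OCc9ccccc9)cc2O[C@@H]1c1ccc(OCc9ccccc9)c(OCc9ccccc9)c1)c1cc(OCc9ccccc9)c(OCc9ccccc9)c(OCc9ccccc9)c1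
F12 | step 15 | S-ethyl thioester of F11 | O=C(O[C@@H]1[C@@H](c2c(OCc9ccccc9)cc(O[Si](C(C)C)(C(C)C)C(C)C)c(c2OCc9ccccc9)[C@H](c4c(OCc9ccccc9)cc(OCc9ccccc9)c5c4O[C@H](c6ccc(OCc9ccccc9)c(OCc9ccccc9)c6)[C@@H](OCc9ccccc9)C5)[C@@H](OC(=O)c7cc(OCc9ccccc9)c(OCc9ccccc9)c(OCc9ccccc9)c7)C(=O)SCC)c2c(OCc9ccccc9)cc(OCc9ccccc9)cc2O[C@@H]1c1ccc(OCc9ccccc9)c(OCc9ccccc9)c1)c1cc(OCc9ccccc9)c(OCc9ccccc9)c(OCc9ccccc9)c1
F13 | step 18 | (1S,2R,3S) epimer of 28 (hydroxyl and gallate anti) | O=C(O[C@@H]1[C@@H](c2c(OCc9ccccc9)cc(O[Si](C(C)C)(C(C)C)C(C)C)c(c2OCc9ccccc9)[C@H](c4c(OCc9ccccc9)cc(OCc9ccccc9)c5c4O[C@H](c6ccc(OCc9ccccc9)c(OCc9ccccc9)c6)[C@@H](OCc9ccccc9)C5)[C@@H](OC(=O)c7cc(OCc9ccccc9)c(OCc9ccccc9)c(OCc9ccccc9)c7)[C@H](c8ccc(OCc9ccccc9)c(OCc9ccccc9)c8)O)c2c(OCc9ccccc9)cc(OCc9ccccc9)cc2O[C@@H]1c1ccc(OCc9ccccc9)c(OCc9ccccc9)c1)c1cc(OCc9ccccc9)c(OCc9ccccc9)c(OCc9ccccc9)c1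
F14 | step 18 | phenol alcohol from F13 (silyl ether replaced by a free hydroxyl) | O=C(O[C@@H]1[C@@H](c2c(OCc9ccccc9)cc(O)c(c2OCc9ccccc9)[C@H](c4c(OCc9ccccc9)cc(OCc9ccccc9)c5c4O[C@H](c6ccc(OCc9ccccc9)c(OCc9ccccc9)c6)[C@@H](OCc9ccccc9)C5)[C@@H](OC(=O)c7cc(OCc9ccccc9)c(OCc9ccccc9)c(OCc9ccccc9)c7)[C@H](c8ccc(OCc9ccccc9)c(OCc9ccccc9)c8)O)c2c(OCc9ccccc9)cc(OCc9ccccc9)cc2O[C@@H]1c1ccc(OCc9ccccc9)c(OCc9ccccc9)c1)c1cc(OCc9ccccc9)c(OCc9ccccc9)c(OCc9ccccc9)c1
A1 | alternative 1 | silicon-tethered triyne (two silyl ynol ethers on diisopropylsilicon and one ethynyl ether) | C[Si](C)(C(C)(C)C)O[C@@H]1[C@@H](C#CO[Si](C(C)C)(C(C)C)OC#C[C@H](c4c(OCc9ccccc9)cc(OCc9ccccc9)c5c4O[C@H](c6ccc(OCc9ccccc9)c(OCc9ccccc9)c6)[C@@H](OCc9ccccc9)C5)[C@@H](O[Si](C)(C)C(C)(C)C)[C@@H](c8ccc(OCc9ccccc9)c(OCc9ccccc9)c8)OC#C)c2c(OCc9ccccc9)cc(OCc9ccccc9)cc2O[C@@H]1c1ccc(OCc9ccccc9)c(OCc9ccccc9)c1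
A2 | alternative 1 | trimer skeleton with O5 and O7 of the middle ring bridged by silicon and both upper 3-oxygens silylated | C[Si](C)(C(C)(C)C)O[C@@H]1[C@@H](c2c(O[Si](C(C)C)(C(C)C)O%10)cc3c(c2%10)[C@H](c4c(OCc9ccccc9)cc(OCc9ccccc9)c5c4O[C@H](c6ccc(OCc9ccccc9)c(OCc9ccccc9)c6)[C@@H](OCc9ccccc9)C5)[C@@H](O[Si](C)(C)C(C)(C)C)[C@@H](c8ccc(OCc9ccccc9)c(OCc9ccccc9)c8)O3)c2c(OCc9ccccc9)cc(OCc9ccccc9)cc2O[C@@H]1c1ccc(OCc9ccccc9)c(OCc9ccccc9)c1
A3 | alternative 2 | trans-epoxide: aryl ether of the upper-unit phloroglucinol ring with the 1-aryl-2,3-epoxy-3-(catechin-8-yl)propyl chain | O=C(O[C@@H]1[C@@H](c2c(OCc9ccccc9)cc(O[C@H](c8ccc(OCc9ccccc9)c(OCc9ccccc9)c8)[C@@H]3O[C@H]3c4c(OCc9ccccc9)cc(OCc9ccccc9)c5c4O[C@H](c6ccc(OCc9ccccc9)c(OCc9ccccc9)c6)[C@@H](OCc9ccccc9)C5)cc2OCc9ccccc9)c2c(OCc9ccccc9)cc(OCc9ccccc9)cc2O[C@@H]1c1ccc(OCc9ccccc9)c(OCc9ccccc9)c1)c1cc(OCc9ccccc9)c(OCc9ccccc9)c(OCc9ccccc9)c1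
A4 | alternative 2 | perbenzylated trimer with the middle 3-hydroxyl free | O=C(O[C@@H]1[C@@H](c2c(OCc9ccccc9)cc3c(c2OCc9ccccc9)[C@H](c4c(OCc9ccccc9)cc(OCc9ccccc9)c5c4O[C@H](c6ccc(OCc9ccccc9)c(OCc9ccccc9)c6)[C@@H](OCc9ccccc9)C5)[C@@H](O)[C@@H](c8ccc(OCc9ccccc9)c(OCc9ccccc9)c8)O3)c2c(OCc9ccccc9)cc(OCc9ccccc9)cc2O[C@@H]1c1ccc(OCc9ccccc9)c(OCc9ccccc9)c1)c1cc(OCc9ccccc9)c(OCc9ccccc9)c(OCc9ccccc9)c1
A5 | alternative 3 | bis-lactol: trimer core with hydroxyl in place of ring B at upper and middle C2 (anomeric mixtures) | O[C@@H]1[C@@H](c2c(OCc9ccccc9)cc3c(c2OCc9ccccc9)[C@H](c4c(OCc9ccccc9)cc(OCc9ccccc9)c5c4O[C@H](c6ccc(OCc9ccccc9)c(OCc9ccccc9)c6)[C@@H](OCc9ccccc9)C5)[C@@H](O)C(O)O3)c2c(OCc9ccccc9)cc(OCc9ccccc9)cc2OC1O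
A6 | alternative 3 | perbenzylated trimer with both upper 3-hydroxyls free | O[C@@H]1[C@@H](c2c(OCc9ccccc9)cc3c(c2OCc9ccccc9)[C@H](c4c(OCc9ccccc9)cc(OCc9ccccc9)c5c4O[C@H](c6ccc(OCc9ccccc9)c(OCc9ccccc9)c6)[C@@H](OCc9ccccc9)C5)[C@@H](O)[C@@H](c8ccc(OCc9ccccc9)c(OCc9ccccc9)c8)O3)c2c(OCc9ccccc9)cc(OCc9ccccc9)cc2O[C@@H]1c1ccc(OCc9ccccc9)c(OCc9ccccc9)c1
A7 | alternative 3 | 3,4-bis(benzyloxy)phenylboronic acid | OB(O)c1ccc(OCc9ccccc9)c(OCc9ccccc9)c1
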